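Target cannot be made faster than 0.0542 M min⁻¹, the pace with every catalyst molecule sitting as catalyst intermediate and leaving by step 2.

    substrate + free catalyst → catalyst intermediate (k1 = 80.1 M⁻¹ min⁻¹)
    catalyst intermediate → free catalyst + target (k2 = 4.93 min⁻¹)
    catalyst intermediate → spent catalyst A (k3 = 0.0594 min⁻¹)
    substrate + catalyst intermediate → spent catalyst B (k4 = 0.0768 M⁻¹ min⁻¹)
    substrate + target → side product (k5 = 0.119 M⁻¹ min⁻¹)

in all of them: free catalyst 11 mM
- noon: substrate 0.50 M (fed, over 40.0 min); time 50 min; all but substrate at the start; substrate goes in evenly over 40.0 min, the run ends at 50 min
- winter: substrate 0.50 M; time 50 min; everything together in a closed stirred flask, run for 50 min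
- midnight: substrate 0.50 M; one stirred flow tank at steady state, fed with the mixture as stated, mean residence time 50 min
- autumn: substrate 0.50 M; one stirred flow tank at steady state, fed with the mixture as stated, mean residence time 250 min

1. the set-up with the highest amount of target at the outlet or at the end, in percent of the substrate put in ("none" if the first two lie within 2 percentage points) (noon / winter / midnight / autumn / none)
2. amount of target at the outlet or at the end, in percent of the substrate put in, noon
3. amount of target at the outlet or at the end, in percent of the substrate put in, winter
4. amount of target at the outlet or at the end, in percent of the substrate put in, midnight
5. amount of target at the outlet or at the end, in percent of the substrate put in, autumn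

- percentages count the substrate that a species holds: one spent catalyst B or side product counts as two
- the stated concentrations are those of everything mixed, before any reaction; amounts are the same in each set-up
- the feed brings no volume worth counting
- run time (noon): 50 min

In winter the whole charge stands in the flask. Free catalyst picks up substrate at 40.0 min⁻¹, faster than the intermediate releases target at 4.93 min⁻¹, so you may reckon with the top pace, which needs 9.22 min for the charge. Meanwhile substrate attacks target. Fold this into the race number Φ = k5[substrate]²/(k2[catalyst]), both at their charges, 0.549: the side step's pace at full substrate and full target, over the catalyst's top pace. With substrate falling and target rising in straight lines, side product, counted twice, comes to Φ/3, or 18.3 %.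

But one number is not enough, because each target made costs k3/k2 of a catalyst. The turnover budget k2[catalyst]/(k3[substrate]) is 1.83, so the working catalyst falls to 45.4 % of its charge and averages 72.6 %. Dividing by that average, I reckon side product at 25.2 % and target at 74.8 % in winter.

In noon the feed of 0.0125 M min⁻¹ is slower than the top pace, so I reckon that catalyst intermediate holds about 0.00254 M of the working catalyst, and that the free catalyst left from the same average takes up the feed. That puts substrate near 0.0286 M, as my average over the dosing time. Side product then comes to k5[substrate] times the dosing time, or 13.6 %, which puts target at 86.4 %. I leave the tanks unreckoned.

The forecast gives 77.5 % for noon, 71.5 % for winter, 72 % for midnight and 78 % for autumn, and answers none: “so I call no clear winner”. My reckoning differs, with noon well ahead.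

The simulation gives 86.2 % for noon, 72.0 % for winter, 72.0 % for midnight and 78.4 % for autumn, so noon leads. The side step is the largest single effect in that lead: struck out, the gap between winter and noon shrinks from 14 percentage points to 0.33 points. Winter holds 26.4 % side product against the 25.2 % reckoned from Φ. The neighbour of winter charged with 0.0066 M of free catalyst has Φ of 0.914 and a budget of 1.10, which reckons target at 44.1 %, and that flask holds 47.2 %.

The numbers were drawn at random within sensible limits; the result is computed.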